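## Retrosynthetic overview

1. Target ⇐ desilylation, C9=C10 saturation and C2 oxidation of macrocyclic carbinol 31. Ring C is closed last through the C1–C2 bond by a NiCl2-catalysed, CrCl2-mediated vinyl iodide–aldehyde coupling.
2. Ring B (oxepane) ⇐ ring-closing metathesis of the C8 vinyl and C11 propenyl groups of seco ether 29.
3. C20–O–C8 tertiary ether ⇐ palladium/boron co-catalysed union of ring A alcohol 13 (fragment A) with vinyl oxirane 27 (fragment B), which fixes C8.
4. 13 ⇐ 2-methylcyclohex-2-en-1-one (Cu-catalysed asymmetric methyl addition, allylation, 1,3-carbonyl transposition, α-iodination, CBS reduction).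
5. 27 ⇐ prop-2-yn-1-ol + (Z)-3-methylpent-2-en-4-yn-1-ol (B-alkyl Suzuki coupling, two Sharpless epoxidations). Ring order: A, then B, then C.

Locants used in names from 28 on (phomactin-type): C1 = ring A carbon bearing ketone C2; C3/C4 = oxirane (C4 bears methyl); C5, C6 = CH2; C7 = CH–OH; C8 = C(CH3)–O; C9, C10 = CH2; C11 = quaternary ring carbon; C12 = CH(CH3); C13 = CH2; C14 = ring CH–OH; C15 = ring carbon bearing C20H2–O. Target = 3R,4R,7R,8S,11R,12S,14R.

Assumption: the ligand antipodes in steps 1 and 21 are taken as those that give the configurations shown (each is fixed by one trial with both antipodes).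

## Fragment A (ring A)

Step 1
Reactants: 1 2-methylcyclohex-2-en-1-one
Product: 3 trimethyl{[(3S)-2,3-dimethylcyclohex-1-en-1-yl]oxy}silane, via aluminium enolate 2 (not isolated)
Conditions: Me3Al (1.4 equiv), Cu(O2C-2-thienyl) (CuTC, 2 mol %), binaphthol-derived phosphoramidite ligand (4 mol %, antipode giving 3S), Et2O, −30 °C; then TMSOTf, THF, −30 → 0 °C
Reagents that add atoms: trimethylaluminium C[Al](C)C; trimethylsilyl triflate C[Si](C)(C)OS(=O)(=O)C(F)(F)F
Why: Copper-catalysed asymmetric conjugate addition of the methyl group sets C12 under ligand control, and O-silylation of the aluminium enolate stores the regiodefined tetrasubstituted enolate.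

Step 2
Reactants: 3 trimethyl{[(3S)-2,3-dimethylcyclohex-1-en-1-yl]oxy}silane
Product: 5 (2R,3S)-2,3-dimethyl-2-(prop-2-en-1-yl)cyclohexan-1-one, via lithium enolate 4 (not isolated)
Conditions: MeLi (1.05 equiv), THF, 0 °C; then allyl iodide, DMPU, −78 → −20 °C
Reagents that add atoms: allyl iodide C=CCI
Why: Regiospecific enolate alkylation; the allyl group enters anti to the neighbouring C12 methyl (axial attack), so the quaternary C11 is formed with the two methyls cis (about 8:1, minor isomer removed by chromatography).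

Step 3
Reactants: 5 (2R,3S)-2,3-dimethyl-2-(prop-2-en-1-yl)cyclohexan-1-one
Product: 6 (2S,3S)-2,3-dimethyl-2-[(1E)-prop-1-en-1-yl]cyclohexan-1-one
Conditions: RuHCl(CO)(PPh3)3 (2 mol %), toluene, 80 °C
Reagents that add atoms: none
Why: Ruthenium hydride olefin isomerisation moves the terminal alkene one position to the more stable (E)-propenyl group, and the quaternary carbon blocks any further migration.

Step 4
Reactants: 6 (2S,3S)-2,3-dimethyl-2-[(1E)-prop-1-en-1-yl]cyclohexan-1-one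
Product: 7 (5S,6S)-5,6-dimethyl-6-[(1E)-prop-1-en-1-yl]cyclohex-2-en-1-one
Conditions: IBX (2.5 equiv), DMSO/fluorobenzene, 70 °C
Reagents that add atoms: none
Why: IBX dehydrogenation of the ketone can only occur on its single enolisable side, giving the enone needed for carbonyl transposition.

Step 5
Reactants: 7 (5S,6S)-5,6-dimethyl-6-[(1E)-prop-1-en-1-yl]cyclohex-2-en-1-one
Product: 8 (5S,6S)-1-{[(4-methoxybenzyl)oxy]methyl}-5,6-dimethyl-6-[(1E)-prop-1-en-1-yl]cyclohex-2-en-1-ol (both C1 epimers)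
Conditions: tributyl{[(4-methoxybenzyl)oxy]methyl}stannane, n-BuLi, THF, −78 °C; then 7, −78 → −40 °C; H2O
Reagents that add atoms: tributyl{[(4-methoxybenzyl)oxy]methyl}stannane CCCC[Sn](CCCC)(CCCC)COCc1ccc(OC)cc1
Why: Tin–lithium exchange gives a small α-alkoxymethyllithium (hydroxymethyl anion equivalent) that adds 1,2 to the hindered enone and brings in C20 with its oxygen; the new carbinol centre is erased in step 6.

Step 6
Reactants: 8 (5S,6S)-1-{[(4-methoxybenzyl)oxy]methyl}-5,6-dimethyl-6-[(1E)-prop-1-en-1-yl]cyclohex-2-en-1-ol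
Product: 9 (4S,5S)-3-{[(4-methoxybenzyl)oxy]methyl}-4,5-dimethyl-4-[(1E)-prop-1-en-1-yl]cyclohex-2-en-1-one
Conditions: pyridinium chlorochromate [C5H5NH][CrO3Cl], 4A MS, CH2Cl2, rt
Reagents that add atoms: none
Why: Dauben–Michno oxidative 1,3-transposition (allylic chromate ester [3,3] shift, then oxidation) moves the oxygen to C14 and the alkene to C1=C15.

Step 7
Reactants: 9 (4S,5S)-3-{[(4-methoxybenzyl)oxy]methyl}-4,5-dimethyl-4-[(1E)-prop-1-en-1-yl]cyclohex-2-en-1-one
Product: 10 (4S,5S)-2-iodo-3-{[(4-methoxybenzyl)oxy]methyl}-4,5-dimethyl-4-[(1E)-prop-1-en-1-yl]cyclohex-2-en-1-one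
Conditions: iodine (3 equiv), pyridine/CH2Cl2, DMAP (cat.), rt
Reagents that add atoms: iodine [I][I]
Why: Johnson α-iodination of the enone (conjugate addition of pyridine, iodination of the enolate, elimination) installs the C1 halide for the later ring C closure.

Step 8
Reactants: 10 (4S,5S)-2-iodo-3-{[(4-methoxybenzyl)oxy]methyl}-4,5-dimethyl-4-[(1E)-prop-1-en-1-yl]cyclohex-2-en-1-one
Product: 11 (1R,4S,5S)-2-iodo-3-{[(4-methoxybenzyl)oxy]methyl}-4,5-dimethyl-4-[(1E)-prop-1-en-1-yl]cyclohex-2-en-1-ol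
Conditions: (S)-Me-CBS oxazaborolidine (0.3 equiv), BH3·SMe2, THF, −40 °C; MeOH
Reagents that add atoms: none
Why: Corey–Bakshi–Shibata reduction; the (S)-catalyst treats the α-iodovinyl side as the large group and delivers hydride to give the 1R carbinol (C14), the same sense as axial attack trans to the C12 methyl.

Step 9
Reactants: 11 (1R,4S,5S)-2-iodo-3-{[(4-methoxybenzyl)oxy]methyl}-4,5-dimethyl-4-[(1E)-prop-1-en-1-yl]cyclohex-2-en-1-ol
Product: 12 tert-butyl{[(1R,4S,5S)-2-iodo-3-{[(4-methoxybenzyl)oxy]methyl}-4,5-dimethyl-4-[(1E)-prop-1-en-1-yl]cyclohex-2-en-1-yl]oxy}dimethylsilane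
Conditions: TBSOTf, 2,6-lutidine, CH2Cl2, −78 → 0 °C
Reagents that add atoms: tert-butyldimethylsilyl triflate CC(C)(C)[Si](C)(C)OS(=O)(=O)C(F)(F)F
Why: Silyl ether formation with the reactive triflate protects the hindered allylic alcohol through to the last step.

Step 10
Reactants: 12 tert-butyl{[(1R,4S,5S)-2-iodo-3-{[(4-methoxybenzyl)oxy]methyl}-4,5-dimethyl-4-[(1E)-prop-1-en-1-yl]cyclohex-2-en-1-yl]oxy}dimethylsilane
Product: 13 [(3R,5S,6S)-3-{[tert-butyl(dimethyl)silyl]oxy}-2-iodo-5,6-dimethyl-6-[(1E)-prop-1-en-1-yl]cyclohex-1-en-1-yl]methanol (fragment A)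
Conditions: DDQ, CH2Cl2/pH 7 buffer, 0 °C
Reagents that add atoms: none
Why: Oxidative cleavage of the 4-methoxybenzyl ether by DDQ frees the C20 hydroxyl and leaves the silyl ether, the vinyl iodide and both alkenes untouched.

## Fragment B (chain)

Step 11
Reactants: 14 prop-2-yn-1-ol
Product: 16 (Z)-3-iodo-2-methylprop-2-en-1-ol, via alkenylmagnesium alkoxide 15 (not isolated)
Conditions: MeMgBr (2.5 equiv), CuI (10 mol %), Et2O, −10 °C → rt; then iodine, −20 °C; aqueous work-up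
Reagents that add atoms: methylmagnesium bromide C[Mg]Br; iodine [I][I]
Why: Copper-catalysed anti-carbomagnesiation of the propargylic alkoxide (Duboudin carbometalation) places magnesium cis to the CH2O group in a five-membered chelate, and iodinolysis with retention gives the Z iodide.

Step 12
Reactants: 17 (Z)-3-methylpent-2-en-4-yn-1-ol
Product: 18 tert-butyldimethyl{[(2Z)-3-methylpent-2-en-4-yn-1-yl]oxy}silane
Conditions: TBSCl, imidazole, CH2Cl2, 0 °C → rt
Reagents that add atoms: tert-butyldimethylsilyl chloride CC(C)(C)[Si](C)(C)Cl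
Why: Standard silylation masks this allylic alcohol so that the first Sharpless epoxidation (step 15) acts only on the other allylic alcohol.

Step 13
Reactants: 18 tert-butyldimethyl{[(2Z)-3-methylpent-2-en-4-yn-1-yl]oxy}silane
Product: 19 tert-butyldimethyl{[(2Z)-3-methylpenta-2,4-dien-1-yl]oxy}silane
Conditions: H2 (1 atm), Pd/CaCO3 poisoned with Pb(OAc)2 (Lindlar catalyst), quinoline, hexane, rt
Reagents that add atoms: none
Why: Lindlar semihydrogenation stops at the alkene and turns the terminal alkyne into the vinyl group needed for hydroboration.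

Step 14
Reactants: 19 tert-butyldimethyl{[(2Z)-3-methylpenta-2,4-dien-1-yl]oxy}silane and 16 (Z)-3-iodo-2-methylprop-2-en-1-ol
Product: 21 (2Z,6Z)-8-{[tert-butyl(dimethyl)silyl]oxy}-2,6-dimethylocta-2,6-dien-1-ol, via alkylborane 20 (not isolated)
Conditions: 9-BBN, THF, 0 °C → rt; then 16, Pd(dppf)Cl2 (5 mol %), AsPh3, Cs2CO3, DMF/H2O, rt
Reagents that add atoms: none
Why: B-alkyl Suzuki–Miyaura coupling; 9-BBN adds to the terminal CH2 of the diene and the palladium-catalysed sp3–sp2 coupling forms the C6–C7 bond with retention of both Z alkenes.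

Step 15
Reactants: 21 (2Z,6Z)-8-{[tert-butyl(dimethyl)silyl]oxy}-2,6-dimethylocta-2,6-dien-1-ol
Product: 22 {(2S,3R)-3-[(3Z)-5-{[tert-butyl(dimethyl)silyl]oxy}-3-methylpent-3-en-1-yl]-2-methyloxiran-2-yl}methanol
Conditions: Ti(OiPr)4 (10 mol %), L-(+)-diethyl tartrate (12 mol %), t-BuOOH, 4A MS, CH2Cl2, −20 °C
Reagents that add atoms: tert-butyl hydroperoxide CC(C)(C)OO
Why: Sharpless asymmetric epoxidation acts only on the free allylic alcohol, and L-(+)-tartrate delivers oxygen to the face that gives the 2S,3R oxirane (the same sense as for nerol and geraniol), setting C8 and C7.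

Step 16
Reactants: 22 {(2S,3R)-3-[(3Z)-5-{[tert-butyl(dimethyl)silyl]oxy}-3-methylpent-3-en-1-yl]-2-methyloxiran-2-yl}methanol
Product: 23 (2R,3R)-3-[(3Z)-5-{[tert-butyl(dimethyl)silyl]oxy}-3-methylpent-3-en-1-yl]-2-methyloxirane-2-carbaldehyde
Conditions: Dess–Martin periodinane, NaHCO3, CH2Cl2, 0 °C → rt
Reagents that add atoms: none
Why: Buffered Dess–Martin oxidation gives the α-quaternary epoxy aldehyde, which cannot epimerise.

Step 17
Reactants: 23 (2R,3R)-3-[(3Z)-5-{[tert-butyl(dimethyl)silyl]oxy}-3-methylpent-3-en-1-yl]-2-methyloxirane-2-carbaldehyde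
Product: 24 tert-butyl{[(2Z)-5-[(2R,3S)-3-ethenyl-3-methyloxiran-2-yl]-3-methylpent-2-en-1-yl]oxy}dimethylsilane
Conditions: Ph3PCH3Br, KHMDS, THF, 0 °C; then 23, −78 → 0 °C
Reagents that add atoms: methyltriphenylphosphonium bromide C[P+](c1ccccc1)(c1ccccc1)c1ccccc1.[Br-]
Why: Wittig methylenation converts the aldehyde into the vinyl group and so creates the vinyl oxirane used in the fragment union.

Step 18
Reactants: 24 tert-butyl{[(2Z)-5-[(2R,3S)-3-ethenyl-3-methyloxiran-2-yl]-3-methylpent-2-en-1-yl]oxy}dimethylsilane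
Product: 25 (2Z)-5-[(2R,3S)-3-ethenyl-3-methyloxiran-2-yl]-3-methylpent-2-en-1-ol
Conditions: TBAF, THF, 0 °C
Reagents that add atoms: none
Why: Fluoride desilylation is neutral to the vinyl oxirane and frees the second allylic alcohol.

Step 19
Reactants: 25 (2Z)-5-[(2R,3S)-3-ethenyl-3-methyloxiran-2-yl]-3-methylpent-2-en-1-ol
Product: 26 [(2S,3R)-3-{2-[(2R,3S)-3-ethenyl-3-methyloxiran-2-yl]ethyl}-3-methyloxiran-2-yl]methanol
Conditions: Ti(OiPr)4 (10 mol %), L-(+)-diethyl tartrate (12 mol %), t-BuOOH, 4A MS, CH2Cl2, −25 °C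
Reagents that add atoms: tert-butyl hydroperoxide CC(C)(C)OO
Why: Second Sharpless asymmetric epoxidation on the nerol-type Z-allylic alcohol; L-(+)-tartrate gives the 2S,3R epoxy alcohol, setting C3 and C4 of the cis-oxirane by reagent control.

Step 20
Reactants: 26 [(2S,3R)-3-{2-[(2R,3S)-3-ethenyl-3-methyloxiran-2-yl]ethyl}-3-methyloxiran-2-yl]methanol
Product: 27 (2R,3R)-3-{2-[(2R,3S)-3-ethenyl-3-methyloxiran-2-yl]ethyl}-3-methyloxirane-2-carbaldehyde (fragment B)
Conditions: Dess–Martin periodinane, NaHCO3, CH2Cl2, 0 °C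
Reagents that add atoms: none
Why: Buffered Dess–Martin oxidation gives the epoxy aldehyde (C2) without opening either oxirane; it is used at once.

## Union and endgame

Step 21
Reactants: 13 [(3R,5S,6S)-3-{[tert-butyl(dimethyl)silyl]oxy}-2-iodo-5,6-dimethyl-6-[(1E)-prop-1-en-1-yl]cyclohex-1-en-1-yl]methanol and 27 (2R,3R)-3-{2-[(2R,3S)-3-ethenyl-3-methyloxiran-2-yl]ethyl}-3-methyloxirane-2-carbaldehyde
Product: 28 seco ether: C20–O–C8 tertiary allylic ether (8S, vinyl and methyl on C8), free 7R hydroxyl, 3,4-epoxy aldehyde, C1 iodide, 14-OTBS and C11 (E)-propenyl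
Conditions: 13 (1.0 equiv), 27 (1.15 equiv), Pd2(dba)3·CHCl3 (2.5 mol %), (R,R)-DACH-phenyl Trost ligand (7.5 mol %), Et3B (5 mol %), CH2Cl2, rt
Reagents that add atoms: none
Why: Proposed new method: a palladium/borane co-catalysed, stereoretentive fragment-coupling etherification of a 2,2,3-trisubstituted vinyl oxirane, in which zerovalent palladium ionises the allylic C8–O bond of 27 with inversion, the freed C7 alkoxide and alcohol 13 are joined on boron, and this borate delivers the alkoxide of 13 to the adjacent, more substituted allyl terminus on the face opposite palladium, so that double inversion gives the 8S ether as the 1,2-adduct (the ligand antipode matched to this pathway is used so that π–σ–π facial exchange cannot erode the ratio, and ionisation of the vinyl oxirane is far faster than oxidative addition to the hindered vinyl iodide); the closest known reaction type is the Pd/trialkylborane addition of simple alcohols to butadiene and isoprene monoepoxides, which has not been shown for an internally substituted, stereodefined vinyl oxirane or as a 1:1 coupling of two advanced fragments.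

Step 22
Reactants: 28 seco ether with free 7-hydroxyl
Product: 29 7-O-triethylsilyl ether of 28
Conditions: TESCl, imidazole, DMAP (cat.), DMF, 0 °C → rt
Reagents that add atoms: chlorotriethylsilane CC[Si](Cl)(CC)CC
Why: Silylation blocks the C7 hydroxyl, which could otherwise attack the 3,4-oxirane to form a tetrahydrofuran and would be oxidised in step 25.

Step 23
Reactants: 29 7-O-triethylsilyl ether of 28
Product: 30 oxepine with rings A and B closed (C9=C10 alkene; C1 iodide, C2 aldehyde, 7-OTES, 14-OTBS)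
Conditions: second-generation Hoveyda–Grubbs catalyst RuCl2(H2IMes)(=CH-C6H4-2-OiPr) (10 mol %), toluene, 90 °C, argon sparge
Reagents that add atoms: none
Why: Ring-closing metathesis between the C8 vinyl and C11 propenyl groups forms the seven-membered ring B and releases propene; the tetrasubstituted vinyl iodide is inert.

Step 24
Reactants: 30 oxepine with C1 iodide and C2 aldehyde
Product: 31 macrocyclic C2 carbinol (rings A, B and C; C2 epimers; 9,10-didehydro; 7-OTES, 14-OTBS)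
Conditions: CrCl2 (10 equiv), NiCl2 (1 mol % of CrCl2), DMSO/THF, rt, 2 mM
Reagents that add atoms: none
Why: Nozaki–Hiyama–Kishi coupling; nickel inserts into the vinyl iodide, transmetalation gives the alkenylchromium, and its addition to the epoxy aldehyde forms the C1–C2 bond and ring C (the carbinol configuration is irrelevant because it is oxidised next).

Step 25
Reactants: 31 macrocyclic C2 carbinol
Product: 32 9,10-didehydro-7-O-TES-14-O-TBS ether of the target (C2 ketone)
Conditions: Dess–Martin periodinane, NaHCO3, CH2Cl2, rt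
Reagents that add atoms: none
Why: Dess–Martin oxidation of the allylic, α-epoxy carbinol gives the cross-conjugated epoxy enone; both other hydroxyls are silylated.

Step 26
Reactants: 32 9,10-didehydro-7-O-TES-14-O-TBS ether of the target
Product: 33 7-O-TES-14-O-TBS ether of the target
Conditions: 2-nitrobenzenesulfonohydrazide, Et3N, CH2Cl2, rt (repeated charges)
Reagents that add atoms: none
Why: Diimide reduction saturates the strained cis-disubstituted ring B alkene and leaves the tetrasubstituted enone alkene, the ketone and the oxirane alone.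

Step 27
Reactants: 33 7-O-TES-14-O-TBS ether of the target
Product: 34 CNP0316768.3
Conditions: HF·pyridine, pyridine, THF, 0 °C → rt
Reagents that add atoms: none
Why: Buffered fluoride cleaves both silyl ethers without opening the α,β-epoxy ketone.

## Compound list

1 | 2-methylcyclohex-2-en-1-one | CC1=CCCCC1=O | starting material
2 | dimethylaluminium (3S)-2,3-dimethylcyclohex-1-en-1-olate | C[C@H]1CCCC(O[Al](C)C)=C1C | intermediate
3 | trimethyl{[(3S)-2,3-dimethylcyclohex-1-en-1-yl]oxy}silane | C[C@H]1CCCC(O[Si](C)(C)C)=C1C | intermediate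
4 | lithium (3S)-2,3-dimethylcyclohex-1-en-1-olate | C[C@H]1CCCC(O[Li])=C1C | intermediate
5 | (2R,3S)-2,3-dimethyl-2-(prop-2-en-1-yl)cyclohexan-1-one | C[C@H]1CCCC(=O)[C@]1(C)CC=C | intermediate
6 | (2S,3S)-2,3-dimethyl-2-[(1E)-prop-1-en-1-yl]cyclohexan-1-one | C[C@H]1CCCC(=O)[C@]1(C)/C=C/C | intermediate
7 | (5S,6S)-5,6-dimethyl-6-[(1E)-prop-1-en-1-yl]cyclohex-2-en-1-one | C[C@H]1CC=CC(=O)[C@]1(C)/C=C/C | intermediate
8 | (5S,6S)-1-{[(4-methoxybenzyl)oxy]methyl}-5,6-dimethyl-6-[(1E)-prop-1-en-1-yl]cyclohex-2-en-1-ol (C1 epimers) | C[C@H]1CC=CC(O)(COCc2ccc(OC)cc2)[C@]1(C)/C=C/C | intermediate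
9 | (4S,5S)-3-{[(4-methoxybenzyl)oxy]methyl}-4,5-dimethyl-4-[(1E)-prop-1-en-1-yl]cyclohex-2-en-1-one | C[C@H]1CC(=O)C=C(COCc2ccc(OC)cc2)[C@]1(C)/C=C/C | intermediate
10 | (4S,5S)-2-iodo-3-{[(4-methoxybenzyl)oxy]methyl}-4,5-dimethyl-4-[(1E)-prop-1-en-1-yl]cyclohex-2-en-1-one | C[C@H]1CC(=O)C(=C(COCc2ccc(OC)cc2)[C@]1(C)/C=C/C)I | intermediate
11 | (1R,4S,5S)-2-iodo-3-{[(4-methoxybenzyl)oxy]methyl}-4,5-dimethyl-4-[(1E)-prop-1-en-1-yl]cyclohex-2-en-1-ol | C[C@H]1C[C@@H](O)C(=C(COCc2ccc(OC)cc2)[C@]1(C)/C=C/C)I | intermediate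
12 | tert-butyl{[(1R,4S,5S)-2-iodo-3-{[(4-methoxybenzyl)oxy]methyl}-4,5-dimethyl-4-[(1E)-prop-1-en-1-yl]cyclohex-2-en-1-yl]oxy}dimethylsilane | C[C@H]1C[C@@H](O[Si](C)(C)C(C)(C)C)C(=C(COCc2ccc(OC)cc2)[C@]1(C)/C=C/C)I | intermediate
13 | [(3R,5S,6S)-3-{[tert-butyl(dimethyl)silyl]oxy}-2-iodo-5,6-dimethyl-6-[(1E)-prop-1-en-1-yl]cyclohex-1-en-1-yl]methanol (fragment A) | C[C@H]1C[C@@H](O[Si](C)(C)C(C)(C)C)C(=C(CO)[C@]1(C)/C=C/C)I | intermediate
14 | prop-2-yn-1-ol | OCC#C | starting material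
15 | bromomagnesium (2Z)-3-(bromomagnesio)-2-methylprop-2-en-1-olate | Br[Mg]/C=C(/C)CO[Mg]Br | intermediate
16 | (Z)-3-iodo-2-methylprop-2-en-1-ol | I/C=C(/C)CO | intermediate
17 | (Z)-3-methylpent-2-en-4-yn-1-ol | OC/C=C(/C)C#C | starting material
18 | tert-butyldimethyl{[(2Z)-3-methylpent-2-en-4-yn-1-yl]oxy}silane | CC(C)(C)[Si](C)(C)OC/C=C(/C)C#C | intermediate
19 | tert-butyldimethyl{[(2Z)-3-methylpenta-2,4-dien-1-yl]oxy}silane | CC(C)(C)[Si](C)(C)OC/C=C(/C)C=C | intermediate
20 | 9-[(3Z)-5-{[tert-butyl(dimethyl)silyl]oxy}-3-methylpent-3-en-1-yl]-9-borabicyclo[3.3.1]nonane | CC(C)(C)[Si](C)(C)OC/C=C(/C)CCB1C2CCCC1CCC2 | intermediate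
21 | (2Z,6Z)-8-{[tert-butyl(dimethyl)silyl]oxy}-2,6-dimethylocta-2,6-dien-1-ol | OC/C(C)=C\CC/C(C)=C\CO[Si](C)(C)C(C)(C)C | intermediate
22 | {(2S,3R)-3-[(3Z)-5-{[tert-butyl(dimethyl)silyl]oxy}-3-methylpent-3-en-1-yl]-2-methyloxiran-2-yl}methanol | OC[C@]1(C)O[C@@H]1CC/C(C)=C\CO[Si](C)(C)C(C)(C)C | intermediate
23 | (2R,3R)-3-[(3Z)-5-{[tert-butyl(dimethyl)silyl]oxy}-3-methylpent-3-en-1-yl]-2-methyloxirane-2-carbaldehyde | O=C[C@]1(C)O[C@@H]1CC/C(C)=C\CO[Si](C)(C)C(C)(C)C | intermediate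
24 | tert-butyl{[(2Z)-5-[(2R,3S)-3-ethenyl-3-methyloxiran-2-yl]-3-methylpent-2-en-1-yl]oxy}dimethylsilane | C=C[C@]1(C)O[C@@H]1CC/C(C)=C\CO[Si](C)(C)C(C)(C)C | intermediate
25 | (2Z)-5-[(2R,3S)-3-ethenyl-3-methyloxiran-2-yl]-3-methylpent-2-en-1-ol | C=C[C@]1(C)O[C@@H]1CC/C(C)=C\CO | intermediate
26 | [(2S,3R)-3-{2-[(2R,3S)-3-ethenyl-3-methyloxiran-2-yl]ethyl}-3-methyloxiran-2-yl]methanol | C=C[C@]1(C)O[C@@H]1CC[C@@]2(C)O[C@H]2CO | intermediate
27 | (2R,3R)-3-{2-[(2R,3S)-3-ethenyl-3-methyloxiran-2-yl]ethyl}-3-methyloxirane-2-carbaldehyde (fragment B) | C=C[C@]1(C)O[C@@H]1CC[C@@]2(C)O[C@H]2C=O | intermediate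
28 | seco ether: fragment A joined through C20–O to C8 (8S; vinyl and methyl on C8), 7R hydroxyl free, 3,4-epoxy aldehyde, C1 iodide, 14-OTBS, C11 (E)-propenyl | C[C@H]1C[C@@H](O[Si](C)(C)C(C)(C)C)C(=C(CO[C@@](C)(C=C)[C@H](O)CC[C@@]2(C)O[C@H]2C=O)[C@]1(C)/C=C/C)I | intermediate
29 | 7-O-triethylsilyl ether of 28 | C[C@H]1C[C@@H](O[Si](C)(C)C(C)(C)C)C(=C(CO[C@@](C)(C=C)[C@H](O[Si](CC)(CC)CC)CC[C@@]2(C)O[C@H]2C=O)[C@]1(C)/C=C/C)I | intermediate
30 | oxepine with rings A and B closed (C9=C10; C1 iodide, C2 aldehyde, 7-OTES, 14-OTBS) | C[C@H]1C[C@@H](O[Si](C)(C)C(C)(C)C)C(=C2CO[C@@](C)(C=C[C@@]21C)[C@H](O[Si](CC)(CC)CC)CC[C@@]1(C)O[C@H]1C=O)I | intermediate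
31 | macrocyclic C2 carbinol (rings A, B, C; C2 epimers; 9,10-didehydro; 7-OTES, 14-OTBS) | C[C@H]1C[C@@H](O[Si](C)(C)C(C)(C)C)C2=C3CO[C@@](C)(C=C[C@@]31C)[C@H](O[Si](CC)(CC)CC)CC[C@@]1(C)O[C@H]1C2O | intermediate
32 | 9,10-didehydro-7-O-TES-14-O-TBS ether of the target | C[C@H]1C[C@@H](O[Si](C)(C)C(C)(C)C)C2=C3CO[C@@](C)(C=C[C@@]31C)[C@H](O[Si](CC)(CC)CC)CC[C@@]1(C)O[C@H]1C2=O | intermediate
33 | 7-O-TES-14-O-TBS ether of the target | C[C@H]1C[C@@H](O[Si](C)(C)C(C)(C)C)C2=C3CO[C@@](C)(CC[C@@]31C)[C@H](O[Si](CC)(CC)CC)CC[C@@]1(C)O[C@H]1C2=O | intermediate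
34 | CNP0316768.3 (3R,4R,7R,8S,11R,12S,14R in the locants above) | C[C@H]1C[C@@H](O)C2=C3CO[C@@](C)(CC[C@@]31C)[C@H](O)CC[C@@]1(C)O[C@H]1C2=O | target

## Step count and risk

Total step count: 27. Longest linear sequence: 17 steps (steps 1–10, then 21–27); the chain branches (steps 11–20) run in parallel.

The three steps most likely to fail:

**Step 21 (the proposed new etherification).** The risk is regiochemistry or the C8 configuration on this more substituted vinyl oxirane. The fallback uses only known reactions, sets out from 25 and 13, and comes back at 28. Alcohol 25 is treated with CO2 and Pd(PPh3)4 in THF to give, with net retention at C8, the vinyl cyclic carbonate F1. K2CO3 in MeOH opens it to the triol F2. NaH and 4-methoxybenzyl chloride (2.2 equiv) protect the primary and secondary hydroxyls and leave the tertiary one, giving the bis(4-methoxybenzyl) ether F3. Alcohol 13 is converted with CBr4 and PPh3 into the allylic bromide F4. KH and 18-crown-6 in THF join the tertiary alkoxide of F3 to F4 in a Williamson reaction, giving the ether F5. DDQ removes both benzyl groups to give the diol F6. Sharpless epoxidation (Ti(OiPr)4, L-(+)-diethyl tartrate, t-BuOOH) of its allylic alcohol gives the epoxy diol F7. PhI(OAc)2 with catalytic TEMPO oxidises only the primary alcohol, which gives 28.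

**Step 23 (ring-closing metathesis between two alkenes that both sit on fully substituted carbons).** The fallback changes the order of ring formation, sets out from 29 and comes back at 32. The CrCl2/NiCl2 coupling is run first on 29 to give the macrocyclic carbinol without ring B F8. Dess–Martin oxidation gives its ketone F9. The metathesis is then run on this pre-organised macrocycle, where the two alkenes are held close, and gives 32.

**Step 24 (closure of the medium ring with a tetrasubstituted vinyl iodide).** The fallback forms the ketone directly by acyl cross-coupling, sets out from 30 and comes back at 32. NaClO2, NaH2PO4 and 2-methylbut-2-ene oxidise 30 to the carboxylic acid F10. Thiophenol, EDC and DMAP give the S-phenyl thioester F11. Hexamethyldistannane and Pd(PPh3)4 convert the vinyl iodide into the trimethylstannane F12. A Liebeskind–Srogl coupling (Pd2(dba)3, tri(2-furyl)phosphine, CuOP(O)Ph2, THF, high dilution) then closes ring C and gives 32 without passing through 31.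

## Further compounds

F1 | step 21 | (4S,5R)-4-ethenyl-5-[(3Z)-5-hydroxy-3-methylpent-3-en-1-yl]-4-methyl-1,3-dioxolan-2-one | C=C[C@]1(C)OC(=O)O[C@@H]1CC/C(C)=C\CO
F2 | step 21 | (2Z,6R,7S)-3,7-dimethylnona-2,8-diene-1,6,7-triol | C=C[C@](C)(O)[C@H](O)CC/C(C)=C\CO
F3 | step 21 | (3S,4R,7Z)-4,9-bis[(4-methoxybenzyl)oxy]-3,7-dimethylnona-1,7-dien-3-ol | C=C[C@](C)(O)[C@H](OCc1ccc(OC)cc1)CC/C(C)=C\COCc1ccc(OC)cc1
F4 | step 21 | {[(1R,4S,5S)-3-(bromomethyl)-2-iodo-4,5-dimethyl-4-[(1E)-prop-1-en-1-yl]cyclohex-2-en-1-yl]oxy}(tert-butyl)dimethylsilane | C[C@H]1C[C@@H](O[Si](C)(C)C(C)(C)C)C(=C(CBr)[C@]1(C)/C=C/C)I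
F5 | step 21 | C20–O–C8 ether of F4 with F3 (7-O- and 2-O-(4-methoxybenzyl), 3Z alkene) | C[C@H]1C[C@@H](O[Si](C)(C)C(C)(C)C)C(=C(CO[C@@](C)(C=C)[C@H](OCc2ccc(OC)cc2)CC/C(C)=C\COCc2ccc(OC)cc2)[C@]1(C)/C=C/C)I
F6 | step 21 | diol from F5 (7-OH and allylic 2-OH free) | C[C@H]1C[C@@H](O[Si](C)(C)C(C)(C)C)C(=C(CO[C@@](C)(C=C)[C@H](O)CC/C(C)=C\CO)[C@]1(C)/C=C/C)I
F7 | step 21 | 3,4-epoxy diol from F6 (C2 primary alcohol) | C[C@H]1C[C@@H](O[Si](C)(C)C(C)(C)C)C(=C(CO[C@@](C)(C=C)[C@H](O)CC[C@@]2(C)O[C@H]2CO)[C@]1(C)/C=C/C)I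
F8 | step 23 | macrocyclic C2 carbinol without ring B (C8 vinyl, C11 propenyl, 7-OTES, 14-OTBS; C2 epimers) | C[C@H]1C[C@@H](O[Si](C)(C)C(C)(C)C)C2=C(CO[C@@](C)(C=C)[C@H](O[Si](CC)(CC)CC)CC[C@@]3(C)O[C@H]3C2O)[C@]1(C)/C=C/C
F9 | step 23 | C2 ketone of F8 | C[C@H]1C[C@@H](O[Si](C)(C)C(C)(C)C)C2=C(CO[C@@](C)(C=C)[C@H](O[Si](CC)(CC)CC)CC[C@@]3(C)O[C@H]3C2=O)[C@]1(C)/C=C/C
F10 | step 24 | C2 carboxylic acid of 30 | C[C@H]1C[C@@H](O[Si](C)(C)C(C)(C)C)C(=C2CO[C@@](C)(C=C[C@@]21C)[C@H](O[Si](CC)(CC)CC)CC[C@@]1(C)O[C@H]1C(=O)O)I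
F11 | step 24 | S-phenyl thioester of F10 | C[C@H]1C[C@@H](O[Si](C)(C)C(C)(C)C)C(=C2CO[C@@](C)(C=C[C@@]21C)[C@H](O[Si](CC)(CC)CC)CC[C@@]1(C)O[C@H]1C(=O)Sc1ccccc1)I
F12 | step 24 | C1 trimethylstannane of F11 | C[C@H]1C[C@@H](O[Si](C)(C)C(C)(C)C)C(=C2CO[C@@](C)(C=C[C@@]21C)[C@H](O[Si](CC)(CC)CC)CC[C@@]1(C)O[C@H]1C(=O)Sc1ccccc1)[Sn](C)(C)C
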